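**The lead.** Take logarithms: let Λ, the lead, be the natural logarithm of the ratio of E to L in a flask. The excess of E over L is then that ratio less one, over the ratio plus one. X is single-handed, so it consumes the mirror images L and E with different rate constants (a kinetic resolution), and Λ grows with the time X is present.

| flask | L | E | G | remark | time |
|---|---|---|---|---|---|
| Wednesday's | 0.34 M | 0.34 M | 1 M | run made earlier |  |
| Tuesday's | 1 M | 1 M | 1 M | run made earlier |  |
| blue | 0.50 M | 0.50 M | 1.00 M |  | 20 min |
| grey | 0.50 M | 0.50 M | 3.00 M |  | 20 min |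

| run | time / min | E / % | L / % | Z / % |
|---|---|---|---|---|
| Wednesday's | 0.667 | 48.9 | 46.8 | 2.4 |
| Wednesday's | 2.00 | 45.3 | 39.4 | 11.9 |
| Wednesday's | 3.00 | 41.5 | 33.2 | 17.3 |
| Wednesday's | 5.00 | 33.2 | 22.3 | 29.7 |
| Wednesday's | 8.00 | 23.2 | 10.7 | 42.5 |
| Wednesday's | 10.0 | 16.6 | 6.2 | 47.9 |
| Wednesday's | 12.0 | 10.4 | 2.8 | 51.4 |
| Tuesday's | 0.667 | 49.2 | 47.8 | 1.7 |
| Tuesday's | 2.00 | 46.9 | 44.7 | 5.6 |
| Tuesday's | 3.00 | 45.3 | 42.0 | 9.7 |
| Tuesday's | 5.00 | 42.1 | 35.5 | 15.7 |
| Tuesday's | 8.00 | 35.4 | 28.3 | 24.9 |
| Tuesday's | 10.0 | 31.9 | 22.6 | 29.7 |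
| Tuesday's | 12.0 | 29.4 | 21.4 | 32.3 |

(readings scatter by 0.5 percentage points)

- the winner by excess of E over L among what is left of the two; "neither" if no more than 2 percentage points parts them (blue / grey / neither)
- excess of E over L among what is left of the two at the end, blue
- excess of E over L among what is left of the two at the end, grey

- X is single-handed; L and E are mirror images of each other, charged as a racemate, each of them at the stated concentration
- as a solid, counted per litre of solution: G
- what was read earlier has a scatter of 0.5 percentage points, one standard deviation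
- at the start none of G is in solution
- an excess is the difference of the two amounts in percent of their sum
- an excess is below zero if the other one leads
- the handed part of X does not stay in what it makes, so the products of the two hands are mirror images too

**The readings.** At 10.0 min, Wednesday's run has Λ = 0.985 with L charged at 0.34 M, and Tuesday's has Λ = 0.345 with L charged at 1 M. Multiplying Λ by the charge c of L and dividing by the time gives 0.0335 M min⁻¹ for Wednesday's run, about the same as 0.0345 M min⁻¹ for Tuesday's. Their mean, 0.0340 M min⁻¹, is the resolving rate w = Λc/t. By that time Tuesday's run has lost L and E together at 0.0910 M min⁻¹, read here as the feed of X from solid G.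

**The reckoning.** At that feed, G in blue lasts 11.0 min, less than the 20 min allowed, so G is blue's limiting reagent. Stopping the lead there gives Λ = 0.747 and an excess of 35.7%. G in grey lasts 33.0 min, longer than the time allowed, so Λ runs on to 1.36 and the excess to 59.1%.

**The forecast.** It names grey, with blue at 30% (20% to 40%) and grey at 50% (38% to 64%), holding that “Grey keeps feeding X”. Both figures are lower than the reckoning above.

**The flask.** Grey ends with the larger excess, 66.2% against 35.4% for blue.

    X ⇌ D (K = 0.840, k = 0.0110 s⁻¹)
    L ⇌ E (k = 7.90 × 10⁻⁴ s⁻¹)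
    G ⇌ X, rate k3*(cs3 - [X]) while solid is left; crystals form when [X] > cs3 (solubility = 0.190 M, k = 0.0100 s⁻¹)
    X → J (k = 0.00160 s⁻¹)
    X + E → Q (k = 0.0260 M⁻¹ s⁻¹)
    X + L → Z (k = 0.0620 M⁻¹ s⁻¹)

**The lead again.** Blue stood at 33.7% after 10.0 min with 14.3% of its G undissolved, and gained 1.7 percentage points by the end, when undissolved G stood at 0%. Grey's final excess corresponds to Λ = 1.59, so its w is 0.0398 M min⁻¹. Grey stopped at 5.0 min is the second case: w gives Λ = 0.340, hence 16.8%, and that flask shows 15.6%.

All runs were computed from invented constants.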